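Numbering used throughout: the lactone atoms are O1, C2 (carbonyl), C3, C4 and C5; C7 is the benzylic CH2 on C3 and C7' is the carbinol carbon on C4. Compounds 1–14 are those of the steps and the compound list.

## The problem

Target 14 is a dibenzylbutyrolactone of the arctigenin type. It has a single γ-lactone (O1–C5) with a 4-hydroxy-3-methoxybenzyl group on C3 and a (3,4-dimethoxyphenyl)hydroxymethyl group on C4, so the task is to build a branched chain C2–C3(–C7)–C4(–C5)–C7' and close one ring. There are three contiguous stereocentres: C3 (R), C4 (R) and C7' (S). C3 is α to the carbonyl, so it is epimerisable, and the 3,4-trans arrangement is the stable one. It can therefore be set last, under the control of C4. C4 and C7' cannot be corrected once made, and because C7' is exocyclic the lactone ring cannot relay one to the other. They have to come from one absolute event or from acyclic induction. The C7' carbinol sits on an electron-rich dimethoxyphenyl ring and is the fragile point. Acid ionises it and invites Friedel–Crafts closure onto the other arene, palladium and hydrogen can cleave it, and its alkoxide can attack C2 and move the lactone onto the benzylic oxygen. The enabling feature is that, with C5 drawn as an ester, C7'–C4–C5 is an aryl β-keto ester carrying an acetate arm (C3–C2) on its acidic carbon, that is, a 2-aroylsuccinate. Its C4–H racemises readily, so one asymmetric ketone reduction can set C7' and C4 together. The new hydroxyl can then only close a five-membered lactone onto C2, which differentiates the two esters but leaves the lactone on the wrong oxygen.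

## Retrosynthesis

Protecting groups. 14 is traced back to silyl ether 13 and then to benzyl ether 12. The carbinol is masked as a hindered silyl ether because it must survive hydride, a lithium enolate and hydrogenation. The phenol is masked as a benzyl ether because the matching benzylic alcohol 10 can be bought. The benzyl group is removed first, while the C7' oxygen is still silylated and so protected from hydrogenolysis. The silyl ether goes last under buffered fluoride, so that neither a free alkoxide nor a strong acid meets the finished lactone.

C3–C7 bond. Cutting the benzyl group from C3 of 12 gives lactone 9 and bromide 11, the latter one step from 10. This cut is preferred over C3–C4 or C4–C7' because C3 is the only centre that can be set under thermodynamic and steric control by its neighbour. Alkylation of the lactone enolate anti to the bulky C4 substituent is the standard way to 3,4-trans lignan lactones. The precursor 9 has two stereocentres and one arene fewer. The forward step only has to be trans-selective and stop at monoalkylation.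

Lactone transposition. 9 is the O1–C5 lactone; the asymmetric step delivers the regioisomer 5, lactonised on the C7' oxygen with C5 as a methyl ester. Hydride cannot tell a lactone from an ester, so 5 is first opened with a secondary amine to the amide 6. The amide holds C2 at the acid level in a form that borohydride leaves alone. Silylation gives 7, the ester is reduced to the primary alcohol 8, and 8 closes onto the amide to give 9. No skeletal bond is made and the stereocentres are not touched. The forward steps need chemoselective lactone aminolysis, ester-over-amide reduction and a lactonisation mild enough for the benzylic silyl ether.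

Key disconnection. 5 is opened in thought at its O–C2 acyl bond to the syn hydroxy diester 4, and the C7'–H bond of 4 is removed to give ketone 3. Only a C–H and a C–O bond form in the forward direction, yet two stereocentres and the ring result. The alternative of setting C7' and C4 in separate steps would cost an extra asymmetric operation. The precursor 3 is racemic, achiral in practice, and one step from bought materials. The reduction must select one ketone face and one of two rapidly interconverting α-epimers.

Succinate assembly. 3 is cut at the C3–C4 bond into β-keto ester 1 and methyl bromoacetate 2. This is a plain enolate alkylation with no selectivity demand beyond monoalkylation.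

## Roads not taken

Alternative 1: The cut is at C4–C5 and C3–C7. A vinylcopper reagent would add to the (S,E)-γ-silyloxy enoate A1 at C4, anti to the silyloxy group, and the ester enolate would be benzylated with bromide 11 to give pentenoate A2. Oxidative cleavage of the vinyl group, reduction, lactonisation and two deprotections would finish the synthesis.
- Merits: two skeletal bonds and two stereocentres form in one operation, the lactone is born on the correct oxygen, and no ester differentiation is needed. In convergence and in the length of the sequence after the key step this road is better than the chosen one.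
- Weak points: A1 already contains the carbinol centre and needs its own asymmetric preparation over several steps. A benzylic, allylic C–O bond γ to an enoate is prone to reductive loss or allylic displacement under organocopper conditions. Anti induction is best established for γ-alkyl rather than γ-aryl substrates. Trapping a copper-derived enolate with a benzylic halide is sluggish and may need a separate enolisation. The alkene cleavage has to be done next to two electron-rich arenes.
- Comparison: the chosen plan sets both fixed centres in one catalytic step on a substrate made in one step, uses no stoichiometric copper, and relies on a facial selection (aryl ketone) whose sense is predictable. It pays for this with the three-step lactone transposition.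

Alternative 2: The cut is at C3–C4 together with a temporary C3–C7' bond. A chiral dirhodium tetracarboxylate or CuOTf–bisoxazoline carbene from the (Z)-cinnamyl diazomalonate A3 would cyclopropanate the alkene intramolecularly and close lactone and cyclopropane at once, giving bicyclic lactone A4. Opening of the donor–acceptor cyclopropane at C7' by an oxygen nucleophile with inversion, benzylation of the malonate-type C3, dealkoxycarbonylation and deprotection would follow.
- Merits: the lactone has its final orientation from the start, C4 is set absolutely, C7' is relayed stereospecifically, and C3 is activated for easy benzylation. On paper this is the most elegant relay and needs no ester differentiation.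
- Weak points: the (Z)-alkene must be made separately. Acceptor/acceptor carbenes from allyl diazomalonates are among the less enantioselective cyclopropanation substrates. The 3,4-dimethoxyphenyl donor pushes the ring opening towards an ionised benzylic intermediate, so the inversion that should give the (S)-carbinol may erode and Friedel–Crafts or elimination pathways open. Oxygen nucleophiles are less reliable in this opening than nitrogen ones, and the dealkoxycarbonylation is hot for a benzylic oxygen function.
- Comparison: the chosen plan is longer after its key step, but each of its stereochemical events belongs to a dependable class.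

Alternative 3: The cut is at O1–C5. A chiral catalyst and a peroxide would convert the 3-substituted cyclobutanone A5 into lactone A6 by migration of one of the two diastereotopic ring CH2 groups (Baeyer–Villiger desymmetrisation). A6 is the same compound as lactone 9, and the endgame would be shared.
- Merits: the three transposition steps disappear. In that stretch this road is clearly shorter.
- Weak points: A5 must already carry the C7' stereocentre, so a second, independent asymmetric operation is needed, and the cyclobutanone has to be built around it. The desymmetrisation then runs under mixed catalyst and substrate control (matched or mismatched). The selectivity of chemical catalysts for branched 3-alkyl cyclobutanones is variable, and the electron-rich arene is exposed to peroxide.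
- Comparison: the chosen plan needs one asymmetric step instead of two and starts from a one-step precursor. Against that it has to carry the amide detour from 5 to 9.

Key step: step 2

Assumption: the (S,S)-configured catalyst is taken to deliver hydride to the Re face of the aryl ketone, as it does with simple aryl alkyl ketones; if the sense were opposite for this substrate, the (R,R)-catalyst would be used and nothing else would change.

## Route

Step 1
Reactants: 1 methyl 3-(3,4-dimethoxyphenyl)-3-oxopropanoate; 2 methyl bromoacetate
Product: 3 dimethyl 2-(3,4-dimethoxybenzoyl)succinate (racemate)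
Conditions: K2CO3, acetone, 50 °C
Reagents that add atoms: none
Why: C-alkylation of a β-keto ester enolate with an α-halo ester; one equivalent of 2 limits dialkylation, and the new stereocentre is deliberately left racemic and labile.

Step 2
Reactants: 3 dimethyl 2-(3,4-dimethoxybenzoyl)succinate
Product: 5 methyl (2S,3S)-2-(3,4-dimethoxyphenyl)-5-oxotetrahydrofuran-3-carboxylate, via syn hydroxy diester 4 (not isolated)
Conditions: RuCl[(S,S)-TsDPEN](p-cymene) (1 mol %), HCO2H/Et3N (5:2), DMF, 35 °C; then PPTS (cat.), toluene, 60 °C
Reagents that add atoms: none
Why: Formate converts the chloride precatalyst into RuH[(S,S)-TsDPEN](p-cymene), which passes hydride from ruthenium and a proton from the ligand NH2 to the ketone in a concerted outer-sphere step; a CH/π contact between the cymene ligand and the dimethoxyphenyl ring orients the aryl group and exposes the Re face, which should give the (S)-carbinol. Triethylamine keeps the two enantiomers of 3 in fast equilibrium through the enol of the C–H flanked by ketone and ester, and the catalyst is expected to reduce the enantiomer that leads to the syn hydroxy diester 4 faster, so the second centre is set by dynamic kinetic resolution. The hydroxyl of 4 then closes the lactone by 5-exo-trig acyl substitution on the CH2CO2Me ester (the ester on the stereocentre could only give a four-membered ring), and the syn diester gives the trans lactone 5, which is also the more stable C3 epimer. The closest known reaction type is the Noyori–Ikariya transfer hydrogenation of α-substituted aryl β-keto esters with dynamic kinetic resolution, together with the reduction–lactonisation of 2-acylsuccinates to paraconates. The step needs ketone face selectivity (secured by the aryl/alkyl difference), racemisation faster than reduction (secured by the acidity of the doubly activated C–H) and lactonisation on one ester only (secured by ring size).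

Step 3
Reactants: 5 methyl (2S,3S)-2-(3,4-dimethoxyphenyl)-5-oxotetrahydrofuran-3-carboxylate
Product: 6 methyl (S)-2-[(S)-(3,4-dimethoxyphenyl)(hydroxy)methyl]-4-oxo-4-(pyrrolidin-1-yl)butanoate
Conditions: pyrrolidine (excess), THF, 40 °C; volatiles removed, used crude
Reagents that add atoms: pyrrolidine, C1CCNC1
Why: Aminolysis of a γ-lactone; the lactone with its benzylic alkoxide leaving group should react well ahead of the α-branched methyl ester, and cleavage is at the acyl C–O bond, so both stereocentres are untouched.

Step 4
Reactants: 6 methyl (S)-2-[(S)-(3,4-dimethoxyphenyl)(hydroxy)methyl]-4-oxo-4-(pyrrolidin-1-yl)butanoate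
Product: 7 methyl (S)-2-[(S)-(tert-butyldimethylsilyloxy)(3,4-dimethoxyphenyl)methyl]-4-oxo-4-(pyrrolidin-1-yl)butanoate
Conditions: TBSOTf, 2,6-lutidine, CH2Cl2, −78 → 0 °C
Reagents that add atoms: tert-butyldimethylsilyl trifluoromethanesulfonate, CC(C)(C)[Si](C)(C)OS(=O)(=O)C(F)(F)F
Why: Silylation of a hindered secondary alcohol with a silyl triflate is fast at low temperature, which traps the carbinol before the hydroxy amide can revert to lactone 5.

Step 5
Reactants: 7 methyl (S)-2-[(S)-(tert-butyldimethylsilyloxy)(3,4-dimethoxyphenyl)methyl]-4-oxo-4-(pyrrolidin-1-yl)butanoate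
Product: 9 (R)-4-[(S)-(tert-butyldimethylsilyloxy)(3,4-dimethoxyphenyl)methyl]dihydrofuran-2(3H)-one, via hydroxy amide 8 (not isolated)
Conditions: LiBH4, THF, 0 °C → rt; aq. NH4Cl work-up; then PPTS (1.2 equiv), toluene, 70 °C
Reagents that add atoms: none
Why: LiBH4 reduces esters but not tertiary amides, and the resulting γ-hydroxy amide undergoes acid-promoted intramolecular alcoholysis to the γ-lactone, with pyrrolidine leaving as its salt; C4 is not involved (its descriptor changes only because the substituent priorities change).

Step 6
Reactants: 10 4-(benzyloxy)-3-methoxybenzyl alcohol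
Product: 11 4-(benzyloxy)-3-methoxybenzyl bromide
Conditions: PBr3, CH2Cl2, 0 °C
Reagents that add atoms: phosphorus tribromide, BrP(Br)Br
Why: Standard conversion of an electron-rich benzylic alcohol into the bromide; the product is used promptly.

Step 7
Reactants: 9 (R)-4-[(S)-(tert-butyldimethylsilyloxy)(3,4-dimethoxyphenyl)methyl]dihydrofuran-2(3H)-one; 11 4-(benzyloxy)-3-methoxybenzyl bromide
Product: 12 (3R,4R)-3-[4-(benzyloxy)-3-methoxybenzyl]-4-[(S)-(tert-butyldimethylsilyloxy)(3,4-dimethoxyphenyl)methyl]dihydrofuran-2(3H)-one
Conditions: LiN(SiMe3)2, THF, −78 °C; then 11, DMPU, −78 → −30 °C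
Reagents that add atoms: none
Why: Lactone enolate alkylation; the benzylic bromide approaches the planar lithium enolate anti to the bulky C4 substituent and should give the 3,4-trans lactone, that is (3R), which is also the thermodynamically preferred epimer.

Step 8
Reactants: 12 (3R,4R)-3-[4-(benzyloxy)-3-methoxybenzyl]-4-[(S)-(tert-butyldimethylsilyloxy)(3,4-dimethoxyphenyl)methyl]dihydrofuran-2(3H)-one
Product: 13 (3R,4R)-4-[(S)-(tert-butyldimethylsilyloxy)(3,4-dimethoxyphenyl)methyl]-3-(4-hydroxy-3-methoxybenzyl)dihydrofuran-2(3H)-one
Conditions: H2 (1 atm), Pd/C, EtOAc, rt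
Reagents that add atoms: none
Why: Hydrogenolysis of an aryl benzyl ether under neutral conditions; the C7' oxygen is still a hindered silyl ether, which should keep the benzylic C–O bond from being cleaved.

Step 9
Reactants: 13 (3R,4R)-4-[(S)-(tert-butyldimethylsilyloxy)(3,4-dimethoxyphenyl)methyl]-3-(4-hydroxy-3-methoxybenzyl)dihydrofuran-2(3H)-one
Product: 14 (3R,4R)-4-[(S)-(3,4-dimethoxyphenyl)(hydroxy)methyl]-3-(4-hydroxy-3-methoxybenzyl)dihydrofuran-2(3H)-one
Conditions: TBAF, AcOH (1:1), THF, 0 °C → rt
Reagents that add atoms: none
Why: Fluoride-mediated desilylation; the acetic acid buffer protonates the liberated alkoxide at once, so it should not attack C2, and the medium is far too weak an acid to ionise the benzylic carbinol, so all three stereocentres stay as set.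

## Compound list

1 | methyl 3-(3,4-dimethoxyphenyl)-3-oxopropanoate | COC(=O)CC(=O)c1ccc(OC)c(OC)c1 | starting material
2 | methyl bromoacetate | COC(=O)CBr | starting material
3 | dimethyl 2-(3,4-dimethoxybenzoyl)succinate (racemate) | COC(=O)CC(C(=O)OC)C(=O)c1ccc(OC)c(OC)c1 | intermediate
4 | dimethyl (S)-2-[(S)-(3,4-dimethoxyphenyl)(hydroxy)methyl]succinate | COC(=O)C[C@H](C(=O)OC)[C@H](O)c1ccc(OC)c(OC)c1 | intermediate
5 | methyl (2S,3S)-2-(3,4-dimethoxyphenyl)-5-oxotetrahydrofuran-3-carboxylate | COC(=O)[C@H]1CC(=O)O[C@@H]1c1ccc(OC)c(OC)c1 | intermediate
6 | methyl (S)-2-[(S)-(3,4-dimethoxyphenyl)(hydroxy)methyl]-4-oxo-4-(pyrrolidin-1-yl)butanoate | COC(=O)[C@@H](CC(=O)N1CCCC1)[C@H](O)c1ccc(OC)c(OC)c1 | intermediate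
7 | methyl (S)-2-[(S)-(tert-butyldimethylsilyloxy)(3,4-dimethoxyphenyl)methyl]-4-oxo-4-(pyrrolidin-1-yl)butanoate | COC(=O)[C@@H](CC(=O)N1CCCC1)[C@H](O[Si](C)(C)C(C)(C)C)c1ccc(OC)c(OC)c1 | intermediate
8 | (R)-3-[(S)-(tert-butyldimethylsilyloxy)(3,4-dimethoxyphenyl)methyl]-4-hydroxy-1-(pyrrolidin-1-yl)butan-1-one | OC[C@@H](CC(=O)N1CCCC1)[C@H](O[Si](C)(C)C(C)(C)C)c1ccc(OC)c(OC)c1 | intermediate
9 | (R)-4-[(S)-(tert-butyldimethylsilyloxy)(3,4-dimethoxyphenyl)methyl]dihydrofuran-2(3H)-one | O=C1C[C@H](CO1)[C@H](O[Si](C)(C)C(C)(C)C)c1ccc(OC)c(OC)c1 | intermediate
10 | 4-(benzyloxy)-3-methoxybenzyl alcohol | COc1cc(CO)ccc1OCc1ccccc1 | starting material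
11 | 4-(benzyloxy)-3-methoxybenzyl bromide | COc1cc(CBr)ccc1OCc1ccccc1 | intermediate
12 | (3R,4R)-3-[4-(benzyloxy)-3-methoxybenzyl]-4-[(S)-(tert-butyldimethylsilyloxy)(3,4-dimethoxyphenyl)methyl]dihydrofuran-2(3H)-one | COc1cc(C[C@H]2C(=O)OC[C@@H]2[C@H](O[Si](C)(C)C(C)(C)C)c2ccc(OC)c(OC)c2)ccc1OCc1ccccc1 | intermediate
13 | (3R,4R)-4-[(S)-(tert-butyldimethylsilyloxy)(3,4-dimethoxyphenyl)methyl]-3-(4-hydroxy-3-methoxybenzyl)dihydrofuran-2(3H)-one | COc1cc(C[C@H]2C(=O)OC[C@@H]2[C@H](O[Si](C)(C)C(C)(C)C)c2ccc(OC)c(OC)c2)ccc1O | intermediate
14 | (3R,4R)-4-[(S)-(3,4-dimethoxyphenyl)(hydroxy)methyl]-3-(4-hydroxy-3-methoxybenzyl)dihydrofuran-2(3H)-one | COc1cc(C[C@H]2C(=O)OC[C@@H]2[C@H](O)c2ccc(OC)c(OC)c2)ccc1O | target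

## Step count and least certain steps

Total: 9 steps. Longest linear sequence: 8 steps (steps 1–5 and 7–9); step 6 is a one-step side branch.

Step 2 (key step).
- What may go wrong: incomplete dynamic resolution. If enolisation of 3 does not outrun hydride transfer, or the catalyst distinguishes the two α-epimers poorly, reduction gives both diastereomers at C4 with the same carbinol configuration, and the cis lactone accompanies 5. Correcting this by base is limited, because the paraconate enolate can open by E1cB loss of the benzylic carboxylate (the Stobbe pathway). A second concern is slow lactonisation that leaves open-chain material.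
- Fallback: this sets out from 3 and returns at 5. Chelation-controlled, syn-selective but racemic reduction of 3 with Zn(BH4)2 in Et2O at 0 °C gives the racemic syn hydroxy diester F1. Catalytic PPTS in warm toluene lactonises it to the racemic trans paraconate F2. Preparative chromatography on a chiral stationary phase separates the enantiomers and delivers 5.

Step 5 (with the aminolysis and silylation that prepare it).
- What may go wrong: the acid needed to expel pyrrolidine may strip the benzylic silyl ether or begin to ionise the benzylic C–O bond. During the reduction the silyl group may shift from the secondary to the new primary oxygen (1,3 O→O migration). Either event frees the C7' oxygen, which then competes for the acyl group and restores a lactone on the wrong oxygen. Upstream, the aminolysis of step 3 can revert on concentration.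
- Fallback: this sets out from 5, returns at 9 and replaces steps 3–5. LiOH (1 equiv) in THF/H2O at 0 °C opens only the lactone to the lithium hydroxy ester carboxylate F3. After drying, TBSCl and imidazole in DMF silylate both oxygens to the silyl ether–silyl ester F4. K2CO3 in aqueous methanol cleaves the silyl ester to the silyloxy acid F5. LiBH4 in THF reduces the methyl ester of its lithium salt to the hydroxy acid F6. F6 lactonises at room temperature on acidification to pH 4, giving 9 without any amine leaving group.

Step 7.
- What may go wrong: sluggish C-alkylation of an enolate flanked by the bulky silyloxybenzyl group, with proton exchange between product and enolate leading to dialkylation and recovered 9.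
- Fallback: this sets out from 9 and returns at 13. Addition of the lithium enolate of 9 to 4-(benzyloxy)-3-methoxybenzaldehyde gives the aldol adduct F7 as a mixture at the two new centres. MsCl/Et3N followed by DBU eliminates to the (E)-benzylidene lactone F8. H2 over Pd/C in EtOAc saturates the alkene and removes the benzyl ether, giving 13 together with its C3 epimer, the cis lactone F9. DBU in toluene equilibrates the mixture to the trans lactone 13, and the route continues with step 9.

## Further compounds

F1 | step 2 | racemic dimethyl syn-2-[(3,4-dimethoxyphenyl)(hydroxy)methyl]succinate, the (S,S) and (R,R) forms in equal amounts | COC(=O)C[C@H](C(=O)OC)[C@H](O)c1ccc(OC)c(OC)c1.COC(=O)C[C@@H](C(=O)OC)[C@@H](O)c1ccc(OC)c(OC)c1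
F2 | step 2 | racemic methyl trans-2-(3,4-dimethoxyphenyl)-5-oxotetrahydrofuran-3-carboxylate, the (2S,3S) and (2R,3R) forms in equal amounts | COC(=O)[C@H]1CC(=O)O[C@@H]1c1ccc(OC)c(OC)c1.COC(=O)[C@@H]1CC(=O)O[C@H]1c1ccc(OC)c(OC)c1
F3 | step 5 | lithium (3S,4S)-4-(3,4-dimethoxyphenyl)-4-hydroxy-3-(methoxycarbonyl)butanoate | [Li+].[O-]C(=O)C[C@H](C(=O)OC)[C@H](O)c1ccc(OC)c(OC)c1
F4 | step 5 | tert-butyldimethylsilyl (3S,4S)-4-(tert-butyldimethylsilyloxy)-4-(3,4-dimethoxyphenyl)-3-(methoxycarbonyl)butanoate | CC(C)(C)[Si](C)(C)OC(=O)C[C@H](C(=O)OC)[C@H](O[Si](C)(C)C(C)(C)C)c1ccc(OC)c(OC)c1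
F5 | step 5 | (3S,4S)-4-(tert-butyldimethylsilyloxy)-4-(3,4-dimethoxyphenyl)-3-(methoxycarbonyl)butanoic acid | OC(=O)C[C@H](C(=O)OC)[C@H](O[Si](C)(C)C(C)(C)C)c1ccc(OC)c(OC)c1
F6 | step 5 | (R)-3-[(S)-(tert-butyldimethylsilyloxy)(3,4-dimethoxyphenyl)methyl]-4-hydroxybutanoic acid | OC(=O)C[C@H](CO)[C@H](O[Si](C)(C)C(C)(C)C)c1ccc(OC)c(OC)c1
F7 | step 7 | (4R)-3-{[4-(benzyloxy)-3-methoxyphenyl](hydroxy)methyl}-4-[(S)-(tert-butyldimethylsilyloxy)(3,4-dimethoxyphenyl)methyl]dihydrofuran-2(3H)-one, mixture at C3 and the new carbinol | COc1cc(C(O)C2C(=O)OC[C@@H]2[C@H](O[Si](C)(C)C(C)(C)C)c2ccc(OC)c(OC)c2)ccc1OCc1ccccc1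
F8 | step 7 | (4R)-3-[(E)-4-(benzyloxy)-3-methoxybenzylidene]-4-[(S)-(tert-butyldimethylsilyloxy)(3,4-dimethoxyphenyl)methyl]dihydrofuran-2(3H)-one | COc1cc(/C=C2/C(=O)OC[C@@H]2[C@H](O[Si](C)(C)C(C)(C)C)c2ccc(OC)c(OC)c2)ccc1OCc1ccccc1
F9 | step 7 | (3S,4R)-4-[(S)-(tert-butyldimethylsilyloxy)(3,4-dimethoxyphenyl)methyl]-3-(4-hydroxy-3-methoxybenzyl)dihydrofuran-2(3H)-one | COc1cc(C[C@@H]2C(=O)OC[C@@H]2[C@H](O[Si](C)(C)C(C)(C)C)c2ccc(OC)c(OC)c2)ccc1O
A1 | alternative 1 | ethyl (S,E)-4-(tert-butyldimethylsilyloxy)-4-(3,4-dimethoxyphenyl)but-2-enoate | CCOC(=O)/C=C/[C@H](O[Si](C)(C)C(C)(C)C)c1ccc(OC)c(OC)c1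
A2 | alternative 1 | ethyl (2R,3S)-2-[4-(benzyloxy)-3-methoxybenzyl]-3-[(S)-(tert-butyldimethylsilyloxy)(3,4-dimethoxyphenyl)methyl]pent-4-enoate | CCOC(=O)[C@H](Cc1ccc(OCc2ccccc2)c(OC)c1)[C@H](C=C)[C@H](O[Si](C)(C)C(C)(C)C)c1ccc(OC)c(OC)c1
A3 | alternative 2 | (Z)-3-(3,4-dimethoxyphenyl)allyl methyl 2-diazomalonate | COC(=O)C(=[N+]=[N-])C(=O)OC/C=C\c1ccc(OC)c(OC)c1
A4 | alternative 2 | methyl (1S,5R,6R)-6-(3,4-dimethoxyphenyl)-2-oxo-3-oxabicyclo[3.1.0]hexane-1-carboxylate (aryl endo) | O=C1OC[C@@H]2[C@H](c3ccc(OC)c(OC)c3)[C@]12C(=O)OC
A5 | alternative 3 | 3-[(S)-(tert-butyldimethylsilyloxy)(3,4-dimethoxyphenyl)methyl]cyclobutan-1-one | O=C1CC(C1)[C@H](O[Si](C)(C)C(C)(C)C)c1ccc(OC)c(OC)c1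
A6 | alternative 3 | (R)-4-[(S)-(tert-butyldimethylsilyloxy)(3,4-dimethoxyphenyl)methyl]dihydrofuran-2(3H)-one | O=C1C[C@H](CO1)[C@H](O[Si](C)(C)C(C)(C)C)c1ccc(OC)c(OC)c1
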